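**Retrosynthetic overview**
1. Combamide C ⇒ seco aldehyde: the 11-membered ring is closed last by intramolecular Knoevenagel condensation of tetramic acid C-3 with the ring D aldehyde; the tetramic acid comes from an N2-Boc-L-ornithine amide and Meldrum's acid.
2. Ring D (cis,cis-cycloocta-1,5-diene) ⇒ ring-closing metathesis after a Z-selective Wittig union of a ring A–C phosphonium salt with aldehyde fragment 2 (two stereocentres from an amine-catalysed Michael addition).
3. cis-Acetyl/methyl pair on ring A ⇒ cis-fused γ-lactone (carbonylative lactonisation, reduction; opened later by selenolate and MeLi); rings B and A ⇒ one Pauson–Khand reaction on ring C.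
4. Ring C (four cis substituents) ⇒ meso endo-norbornene diol, desymmetrised by a lipase and opened by ethenolysis; ornithine ⇒ phase-transfer-catalysed Michael addition of a glycine imine to acrylonitrile.
5. Ring order: C → B and A together → D → tetramic acid → 11-membered ring (A = acetyl/methyl cyclopentane, B = central cyclopentane, C = cyclopentane fused to D, D = cyclooctadiene).

Assumption: the lipase of step 10 differentiates the two enantiotopic hydroxymethyl groups of 19 in the sense drawn for 20.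

**Route**

Step 1
Reactants: 1 tert-butyl N-(diphenylmethylene)glycinate; 2 acrylonitrile
Product: 3 tert-butyl (S)-4-cyano-2-[(diphenylmethylene)amino]butanoate
Conditions: O-allyl-N-(9-anthracenylmethyl)cinchonidinium bromide (10 mol%), CsOH·H2O (20 mol%), CH2Cl2, −55 °C
Reagents that add atoms: none
Why: Asymmetric phase-transfer-catalysed Michael addition in which the chiral ammonium–enolate ion pair exposes one enolate face and sets the S α-carbon, the first stereocentre of the route.

Step 2
Reactants: 3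
Product: 5 (S)-2-[(tert-butoxycarbonyl)amino]-4-cyanobutanoic acid, via amino acid 4 (not isolated)
Conditions: TFA/CH2Cl2/H2O, rt; evaporate; Boc2O, NaHCO3, dioxane/H2O, rt
Reagents that add atoms: di-tert-butyl dicarbonate, CC(C)(C)OC(=O)OC(=O)OC(C)(C)C
Why: Acidolysis removes the imine and the tert-butyl ester while the nitrile survives, and carbamate formation follows without touching the stereocentre.

Step 3
Reactants: 5
Product: 6 N2-(tert-butoxycarbonyl)-L-ornithine
Conditions: H2 (4 atm), PtO2, AcOH, rt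
Reagents that add atoms: none
Why: Catalytic hydrogenation of the nitrile to the primary amine, with the acidic medium suppressing secondary-amine formation and the Boc group unaffected.

Step 4
Reactants: 7 2-[(tert-butyldiphenylsilyl)oxy]acetaldehyde; 8 nitromethane
Product: 11 (E)-tert-butyl[(3-nitroprop-2-en-1-yl)oxy]diphenylsilane, via nitro alcohol 9 (not isolated), via mesylate 10 (not isolated)
Conditions: MeNO2 (excess), Et3N (cat.), rt; evaporate; MsCl, Et3N, CH2Cl2, −20 → 0 °C
Reagents that add atoms: none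
Why: Henry addition followed by mesylation and E1cB elimination gives the thermodynamically favoured E nitroalkene.

Step 5
Reactants: 12 3-[(tert-butyldimethylsilyl)oxy]propanal; 11 (E)-tert-butyl[(3-nitroprop-2-en-1-yl)oxy]diphenylsilane
Product: 13 (2S,3R)-2-{[(tert-butyldimethylsilyl)oxy]methyl}-3-{[(tert-butyldiphenylsilyl)oxy]methyl}-4-nitrobutanal
Conditions: (S)-2-[diphenyl(trimethylsilyloxy)methyl]pyrrolidine (10 mol%), 4-nitrophenol (10 mol%), toluene, 0 °C → rt
Reagents that add atoms: none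
Why: Enamine-catalysed Michael addition (Hayashi–Jørgensen) in which the bulky silyloxydiphenylmethyl group shields one enamine face and the acyclic synclinal transition state gives the syn (2S,3R) adduct.

Step 6
Reactants: 13
Product: 14 (3S,4R)-3-{[(tert-butyldimethylsilyl)oxy]methyl}-4-{[(tert-butyldiphenylsilyl)oxy]methyl}-5-nitropent-1-ene
Conditions: Ph3PCH3Br (2.5 equiv), KN(SiMe3)2 (2.4 equiv), THF, −78 → 0 °C
Reagents that add atoms: methyltriphenylphosphonium bromide, C[P+](c1ccccc1)(c1ccccc1)c1ccccc1.[Br-]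
Why: Wittig methylenation in which the first equivalent of ylide parks the acidic nitro group as its nitronate, so the aldehyde is olefinated at low temperature without loss of the α-stereocentre.

Step 7
Reactants: 14
Product: 15 (2S,3R)-3-{[(tert-butyldiphenylsilyl)oxy]methyl}-2-ethenyl-4-nitrobutan-1-ol
Conditions: PPTS (20 mol%), MeOH, rt
Reagents that add atoms: none
Why: Acid-catalysed methanolysis cleaves the primary tert-butyldimethylsilyl ether selectively in the presence of the bulkier tert-butyldiphenylsilyl ether.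

Step 8
Reactants: 15
Product: 17 tert-butyl{[(2R,3S)-3-(1,3-dioxolan-2-yl)-2-(nitromethyl)pent-4-en-1-yl]oxy}diphenylsilane, via aldehyde 16 (not isolated)
Conditions: Dess–Martin periodinane, NaHCO3, CH2Cl2, 0 °C; filter, concentrate cold; Me3SiOCH2CH2OSiMe3, Me3SiOTf (5 mol%), CH2Cl2, −78 °C
Reagents that add atoms: 1,2-bis(trimethylsilyloxy)ethane, C[Si](C)(C)OCCO[Si](C)(C)C
Why: Buffered Dess–Martin oxidation followed at once by Noyori acetalisation under aprotic low-temperature conditions masks the α-vinyl aldehyde before it can epimerise or move into conjugation.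

Step 9
Reactants: 17
Product: 18 (2S,3S)-2-{[(tert-butyldiphenylsilyl)oxy]methyl}-3-(1,3-dioxolan-2-yl)pent-4-enal (fragment 2)
Conditions: NaOMe, MeOH, 0 °C; then aq. TiCl3, NH4OAc (pH 5–6), THF, 0 °C → rt
Reagents that add atoms: water, O
Why: Nef reaction in McMurry's reductive form, in which the nitronate is reduced by TiCl3 to the imine and hydrolysed under buffered conditions that spare the dioxolane, the silyl ether and the α-stereocentre.

Step 10
Reactants: 19 meso-[(1R,2S,3R,4S)-bicyclo[2.2.1]hept-5-ene-2,3-diyl]dimethanol (endo,endo)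
Product: 20 [(1R,2S,3R,4S)-3-(hydroxymethyl)bicyclo[2.2.1]hept-5-en-2-yl]methyl acetate
Conditions: Burkholderia cepacia lipase (lipase PS, immobilised), vinyl acetate, t-BuOMe, 25 °C
Reagents that add atoms: vinyl acetate, CC(=O)OC=C
Why: A lipase (serine hydrolase) catalyses irreversible transesterification of only one of the two enantiotopic hydroxymethyl groups of the meso diol (desymmetrisation), which fixes the absolute configuration of all four ring C stereocentres.

Step 11
Reactants: 20
Product: 21 [(1R,2S,3R,4S)-3-{[(triisopropylsilyl)oxy]methyl}bicyclo[2.2.1]hept-5-en-2-yl]methyl acetate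
Conditions: i-Pr3SiCl, imidazole, DMF, rt
Reagents that add atoms: chlorotriisopropylsilane, CC(C)[Si](Cl)(C(C)C)C(C)C
Why: Standard silylation of the remaining primary alcohol gives an ether that survives every step up to step 21.

Step 12
Reactants: 21
Product: 22 ring C diene acetate (all-cis cyclopentane: CH2OAc at C-1, CH2OSi(i-Pr)3 at C-2, vinyl at C-3 and C-5)
Conditions: first-generation Grubbs catalyst RuCl2(PCy3)2(=CHPh) (3 mol%), ethene (1 atm), CH2Cl2 (0.02 M), rt
Reagents that add atoms: ethene, C=C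
Why: Ring-opening cross-metathesis with ethene releases the norbornene strain and leaves the four stereocentres untouched, giving ring C with four cis substituents.

Step 13
Reactants: 22
Product: 23 ring C diene alcohol (CH2OH in place of CH2OAc)
Conditions: K2CO3, MeOH, rt
Reagents that add atoms: none
Why: Base-catalysed transesterification removes the acetate.

Step 14
Reactants: 23
Product: 25 silylated enyne (CH2C≡CSiMe3 in place of CH2OH), via triflate 24 (not isolated)
Conditions: Tf2O, 2,6-lutidine, CH2Cl2, −78 °C; then LiC≡CSiMe3 (from HC≡CSiMe3 and n-BuLi), THF/DMPU, −78 → −20 °C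
Reagents that add atoms: lithium (trimethylsilyl)acetylide, [Li]C#C[Si](C)(C)C
Why: SN2 displacement of the primary triflate by the acetylide installs the propargyl arm, and no stereocentre is involved.

Step 15
Reactants: 25
Product: 26 1,6-enyne (all-cis cyclopentane: propargyl at C-1, CH2OSi(i-Pr)3 at C-2, vinyl at C-3 and C-5)
Conditions: K2CO3, MeOH, rt
Reagents that add atoms: none
Why: Methanolysis of the alkynyl C–Si bond frees the terminal alkyne needed for the cyclocarbonylation.

Step 16
Reactants: 26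
Product: 28 tricyclic enone (rings A–C cis-anti-cis; ring A cyclopentenone with C=C at the A/B fusion), via dicobalt hexacarbonyl alkyne complex 27 (not isolated)
Conditions: Co2(CO)8, CH2Cl2, rt; then N-methylmorpholine N-oxide, 0 °C → rt
Reagents that add atoms: octacarbonyldicobalt (delivers one CO), [Co].[Co].[C-]#[O+].[C-]#[O+].[C-]#[O+].[C-]#[O+].[C-]#[O+].[C-]#[O+].[C-]#[O+].[C-]#[O+]
Why: The intramolecular Pauson–Khand reaction of the 1,6-enyne builds rings B and A at once (the other vinyl group could only give a bridged ring), and the new ring-fusion carbon forms with ring A on the convex face of the B/C bicycle, which is the cis-anti-cis arrangement.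

Step 17
Reactants: 28
Product: 30 tricyclic enone with a convex-face CH2OSiEt3 group on the ring A carbon between the carbonyl and the A/B fusion, via aldol adduct 29 (not isolated)
Conditions: LiN(i-Pr)2, THF, −78 °C; CH2O (gas); then Et3SiCl, −78 → 0 °C
Reagents that add atoms: formaldehyde, C=O; chlorotriethylsilane, CC[Si](Cl)(CC)CC
Why: Aldol reaction of the kinetic α'-enolate with formaldehyde from the convex face, anti to the adjacent ring B bond, sets the future methyl-bearing centre, and the alkoxide is capped in the flask.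

Step 18
Reactants: 30
Product: 32 ring A enol triflate with cis A/B fusion and free hydroxymethyl group, via silyl ether triflate 31 (not isolated)
Conditions: Li, NH3 (l)/THF, t-BuOH (1 equiv), −78 °C; evaporate NH3; PhNTf2, THF, 0 °C; then AcOH/THF/H2O, rt
Reagents that add atoms: N-phenylbis(trifluoromethanesulfonimide), O=S(=O)(N(c1ccccc1)S(=O)(=O)C(F)(F)F)C(F)(F)F
Why: Dissolving-metal conjugate reduction gives the only accessible cis ring fusion and a regiodefined lithium enolate that is trapped as the enol triflate, after which mild acid removes only the triethylsilyl group.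

Step 19
Reactants: 32
Product: 33 α,β-unsaturated γ-lactone fused to ring A
Conditions: Pd(PPh3)4 (5 mol%), CO (1 atm), n-Bu3N, LiCl, MeCN, 65 °C
Reagents that add atoms: carbon monoxide, [C-]#[O+]
Why: Palladium-catalysed carbonylation of the enol triflate with intramolecular capture of the acylpalladium species by the neighbouring hydroxymethyl group closes the unsaturated five-membered lactone.

Step 20
Reactants: 33
Product: 34 saturated cis-fused γ-lactone on ring A (acyl carbon and CH2O carbon cis on the convex face)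
Conditions: Mg, MeOH, 0 °C → rt; then 1 M HCl
Reagents that add atoms: none
Why: Conjugate reduction by magnesium in methanol under equilibrating conditions can only deliver the cis-fused γ-lactone, so the acyl carbon ends up cis to the CH2O carbon, which is the cis acetyl/methyl relation of the target.

Step 21
Reactants: 34
Product: 35 lactone alcohol (ring C CH2OH)
Conditions: Bu4NF, THF, 0 °C
Reagents that add atoms: none
Why: Fluoride cleaves the triisopropylsilyl ether and leaves the lactone untouched.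

Step 22
Reactants: 35
Product: 36 lactone iodide (ring C CH2I)
Conditions: I2, PPh3, imidazole, CH2Cl2, 0 °C → rt
Reagents that add atoms: iodine, II
Why: Appel-type iodination of the primary alcohol under neutral conditions.

Step 23
Reactants: 36
Product: 37 lactone triphenylphosphonium iodide
Conditions: PPh3, MeCN, 85 °C (sealed tube)
Reagents that add atoms: triphenylphosphine, c1ccc(cc1)P(c1ccccc1)c1ccccc1
Why: SN2 quaternisation of triphenylphosphine by the primary iodide.

Step 24
Reactants: 37 lactone triphenylphosphonium iodide; 18 fragment 2 aldehyde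
Product: 39 Z-configured Wittig triene (rings A–C lactone joined to fragment 2), via ylide 38 (not isolated)
Conditions: NaN(SiMe3)2 (1.0 equiv), THF, −78 °C; then 18, −78 °C → rt
Reagents that add atoms: none
Why: Wittig reaction of the non-stabilised ylide under lithium-free conditions gives the Z alkene by kinetic control and joins fragment 2 to the tricycle without touching any stereocentre.

Step 25
Reactants: 39
Product: 40 pentacyclic lactone containing ring D (cis,cis-cycloocta-1,5-diene)
Conditions: second-generation Grubbs catalyst RuCl2(H2IMes)(PCy3)(=CHPh) (10 mol%), CH2Cl2 (1 mM), 40 °C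
Reagents that add atoms: none
Why: Ring-closing metathesis of the two vinyl groups, preorganised by the cis ring C substituents and the Z alkene, closes ring D with loss of ethene, and the eight-membered ring allows only a Z double bond.

Step 26
Reactants: 40
Product: 41 ring A carboxylic acid with cis CH2SePh group
Conditions: PhSeH, NaH, THF/HMPA, 65 °C; then 1 M HCl
Reagents that add atoms: benzeneselenol, [SeH]c1ccccc1
Why: SN2 attack of the soft selenolate at the lactone CH2–O carbon opens the ring to the carboxylic acid without involving the stereocentre next to the carbonyl.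

Step 27
Reactants: 41
Product: 42 ring A carboxylic acid with cis methyl group
Conditions: Bu3SnH, AIBN (cat.), benzene, 80 °C
Reagents that add atoms: none
Why: Radical chain reduction of the C–Se bond turns the CH2SePh group into the methyl group.

Step 28
Reactants: 42
Product: 43 ring A methyl ketone (acetyl cis to methyl)
Conditions: MeLi (3 equiv), THF, 0 °C; Me3SiCl; aq. NH4Cl
Reagents that add atoms: methyllithium, [Li]C
Why: Addition of methyllithium to the lithium carboxylate stops at the geminal dialkoxide, which cannot enolise, so the acetyl group appears only on work-up with the cis configuration kept.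

Step 29
Reactants: 43
Product: 44 ring D primary alcohol
Conditions: Bu4NF, AcOH (1:1), THF, rt
Reagents that add atoms: none
Why: Buffered fluoride removes the tert-butyldiphenylsilyl ether without base that could epimerise the ketone.

Step 30
Reactants: 44
Product: 45 ring D carboxylic acid
Conditions: TEMPO (20 mol%), PhI(OAc)2, MeCN/aq. phosphate buffer (pH 7), rt
Reagents that add atoms: water, O
Why: Oxoammonium-mediated oxidation of the primary alcohol through the aldehyde hydrate to the acid under near-neutral conditions avoids migration of the β,γ double bond.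

Step 31
Reactants: 45 ring D carboxylic acid; 6 N2-(tert-butoxycarbonyl)-L-ornithine
Product: 47 ornithine amide acid, via succinimidyl ester 46 (not isolated)
Conditions: N-hydroxysuccinimide, EDC·HCl, CH2Cl2, 0 °C → rt; then 6, NaHCO3, DMF/H2O, rt
Reagents that add atoms: none
Why: Active-ester aminolysis acylates only the free side-chain amine of 6 and needs no protection of its carboxylic acid.

Step 32
Reactants: 47
Product: 49 N-Boc tetramic acid, via acyl Meldrum's acid 48 (not isolated)
Conditions: Meldrum's acid, EDC·HCl, DMAP, CH2Cl2, 0 °C → rt; aq. KHSO4 wash; EtOAc, reflux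
Reagents that add atoms: Meldrum's acid, CC1(C)OC(=O)CC(=O)O1
Why: C-acylation of Meldrum's acid followed by thermal loss of acetone and CO2 gives an acylketene that is trapped by the carbamate nitrogen (Jouin tetramic acid synthesis) without racemisation of the α-carbon.

Step 33
Reactants: 49
Product: 51 Combamide C, via seco aldehyde 50 (not isolated)
Conditions: TFA/H2O (95:5), 0 °C; then added dropwise to MeCN (final 1 mM) containing ethylenediammonium diacetate (20 mol%), rt
Reagents that add atoms: none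
Why: Acid removes the Boc group and the dioxolane, and intramolecular Knoevenagel condensation of tetramic acid C-3 with the liberated aldehyde closes the 11-membered ring, whose size dictates the alkene geometry of the target.

**Compound list**
1 | tert-butyl N-(diphenylmethylene)glycinate | CC(C)(C)OC(=O)CN=C(c1ccccc1)c1ccccc1 | starting material
2 | acrylonitrile | C=CC#N | starting material
3 | tert-butyl (S)-4-cyano-2-[(diphenylmethylene)amino]butanoate | CC(C)(C)OC(=O)[C@H](CCC#N)N=C(c1ccccc1)c1ccccc1 | intermediate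
4 | (S)-2-amino-4-cyanobutanoic acid | N[C@@H](CCC#N)C(O)=O | intermediate
5 | (S)-2-[(tert-butoxycarbonyl)amino]-4-cyanobutanoic acid | CC(C)(C)OC(=O)N[C@@H](CCC#N)C(O)=O | intermediate
6 | N2-(tert-butoxycarbonyl)-L-ornithine | CC(C)(C)OC(=O)N[C@@H](CCCN)C(O)=O | intermediate
7 | 2-[(tert-butyldiphenylsilyl)oxy]acetaldehyde | O=CCO[Si](c1ccccc1)(c1ccccc1)C(C)(C)C | starting material
8 | nitromethane | C[N+](=O)[O-] | starting material
9 | 1-[(tert-butyldiphenylsilyl)oxy]-3-nitropropan-2-ol (racemic) | OC(CO[Si](c1ccccc1)(c1ccccc1)C(C)(C)C)C[N+](=O)[O-] | intermediate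
10 | 1-[(tert-butyldiphenylsilyl)oxy]-3-nitropropan-2-yl methanesulfonate (racemic) | CS(=O)(=O)OC(CO[Si](c1ccccc1)(c1ccccc1)C(C)(C)C)C[N+](=O)[O-] | intermediate
11 | (E)-tert-butyl[(3-nitroprop-2-en-1-yl)oxy]diphenylsilane | [O-][N+](=O)/C=C/CO[Si](c1ccccc1)(c1ccccc1)C(C)(C)C | intermediate
12 | 3-[(tert-butyldimethylsilyl)oxy]propanal | O=CCCO[Si](C)(C)C(C)(C)C | starting material
13 | (2S,3R)-2-{[(tert-butyldimethylsilyl)oxy]methyl}-3-{[(tert-butyldiphenylsilyl)oxy]methyl}-4-nitrobutanal | O=C[C@H](CO[Si](C)(C)C(C)(C)C)[C@@H](CO[Si](c1ccccc1)(c1ccccc1)C(C)(C)C)C[N+](=O)[O-] | intermediate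
14 | (3S,4R)-3-{[(tert-butyldimethylsilyl)oxy]methyl}-4-{[(tert-butyldiphenylsilyl)oxy]methyl}-5-nitropent-1-ene | C=C[C@H](CO[Si](C)(C)C(C)(C)C)[C@@H](CO[Si](c1ccccc1)(c1ccccc1)C(C)(C)C)C[N+](=O)[O-] | intermediate
15 | (2S,3R)-3-{[(tert-butyldiphenylsilyl)oxy]methyl}-2-ethenyl-4-nitrobutan-1-ol | C=C[C@H](CO)[C@@H](CO[Si](c1ccccc1)(c1ccccc1)C(C)(C)C)C[N+](=O)[O-] | intermediate
16 | (2S,3R)-3-{[(tert-butyldiphenylsilyl)oxy]methyl}-2-ethenyl-4-nitrobutanal | C=C[C@H](C=O)[C@@H](CO[Si](c1ccccc1)(c1ccccc1)C(C)(C)C)C[N+](=O)[O-] | intermediate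
17 | tert-butyl{[(2R,3S)-3-(1,3-dioxolan-2-yl)-2-(nitromethyl)pent-4-en-1-yl]oxy}diphenylsilane | C=C[C@H](C1OCCO1)[C@@H](CO[Si](c2ccccc2)(c2ccccc2)C(C)(C)C)C[N+](=O)[O-] | intermediate
18 | (2S,3S)-2-{[(tert-butyldiphenylsilyl)oxy]methyl}-3-(1,3-dioxolan-2-yl)pent-4-enal (fragment 2) | C=C[C@H](C1OCCO1)[C@@H](CO[Si](c2ccccc2)(c2ccccc2)C(C)(C)C)C=O | intermediate
19 | meso-[(1R,2S,3R,4S)-bicyclo[2.2.1]hept-5-ene-2,3-diyl]dimethanol (endo,endo) | OC[C@@H]1[C@H](CO)[C@@H]2C=C[C@H]1C2 | starting material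
20 | [(1R,2S,3R,4S)-3-(hydroxymethyl)bicyclo[2.2.1]hept-5-en-2-yl]methyl acetate | CC(=O)OC[C@@H]1[C@H](CO)[C@@H]2C=C[C@H]1C2 | intermediate
21 | [(1R,2S,3R,4S)-3-{[(triisopropylsilyl)oxy]methyl}bicyclo[2.2.1]hept-5-en-2-yl]methyl acetate | CC(=O)OC[C@@H]1[C@H](CO[Si](C(C)C)(C(C)C)C(C)C)[C@@H]2C=C[C@H]1C2 | intermediate
22 | ring C diene acetate (all-cis cyclopentane: CH2OAc at C-1, CH2OSi(i-Pr)3 at C-2, vinyl at C-3 and C-5) | CC(=O)OC[C@@H]1[C@H](CO[Si](C(C)C)(C(C)C)C(C)C)[C@H](C=C)C[C@@H]1C=C | intermediate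
23 | ring C diene alcohol (CH2OH in place of CH2OAc) | OC[C@@H]1[C@H](CO[Si](C(C)C)(C(C)C)C(C)C)[C@H](C=C)C[C@@H]1C=C | intermediate
24 | ring C diene trifluoromethanesulfonate | O=S(=O)(OC[C@@H]1[C@H](CO[Si](C(C)C)(C(C)C)C(C)C)[C@H](C=C)C[C@@H]1C=C)C(F)(F)F | intermediate
25 | silylated enyne (CH2C≡CSiMe3 arm) | C[Si](C)(C)C#CC[C@@H]1[C@H](CO[Si](C(C)C)(C(C)C)C(C)C)[C@H](C=C)C[C@@H]1C=C | intermediate
26 | 1,6-enyne (all-cis cyclopentane: propargyl at C-1, CH2OSi(i-Pr)3 at C-2, vinyl at C-3 and C-5) | C#CC[C@@H]1[C@H](CO[Si](C(C)C)(C(C)C)C(C)C)[C@H](C=C)C[C@@H]1C=C | intermediate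
27 | dicobalt hexacarbonyl complex of alkyne 26 (coordination written as a dot-separated string) | C#CC[C@@H]1[C@H](CO[Si](C(C)C)(C(C)C)C(C)C)[C@H](C=C)C[C@@H]1C=C.[Co].[Co].[C-]#[O+].[C-]#[O+].[C-]#[O+].[C-]#[O+].[C-]#[O+].[C-]#[O+] | intermediate
28 | tricyclic enone (rings A–C cis-anti-cis; ring A cyclopentenone; ring C with cis vinyl and CH2OSi(i-Pr)3) | O=C1C=C2C[C@@H]3[C@H](CO[Si](C(C)C)(C(C)C)C(C)C)[C@H](C=C)C[C@@H]3[C@H]2C1 | intermediate
29 | aldol adduct: enone 28 with convex-face CH2OH next to the ketone (formed as lithium alkoxide) | O=C1C=C2C[C@@H]3[C@H](CO[Si](C(C)C)(C(C)C)C(C)C)[C@H](C=C)C[C@@H]3[C@H]2[C@@H]1CO | intermediate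
30 | triethylsilyl ether of 29 | O=C1C=C2C[C@@H]3[C@H](CO[Si](C(C)C)(C(C)C)C(C)C)[C@H](C=C)C[C@@H]3[C@H]2[C@@H]1CO[Si](CC)(CC)CC | intermediate
31 | ring A enol triflate, cis A/B fusion, triethylsilyl ether | O=S(=O)(OC1=C[C@H]2C[C@@H]3[C@H](CO[Si](C(C)C)(C(C)C)C(C)C)[C@H](C=C)C[C@@H]3[C@H]2[C@@H]1CO[Si](CC)(CC)CC)C(F)(F)F | intermediate
32 | ring A enol triflate, cis A/B fusion, free hydroxymethyl | O=S(=O)(OC1=C[C@H]2C[C@@H]3[C@H](CO[Si](C(C)C)(C(C)C)C(C)C)[C@H](C=C)C[C@@H]3[C@H]2[C@@H]1CO)C(F)(F)F | intermediate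
33 | α,β-unsaturated γ-lactone fused to ring A | O=C1OC[C@@H]2C1=C[C@H]4C[C@@H]3[C@H](CO[Si](C(C)C)(C(C)C)C(C)C)[C@H](C=C)C[C@@H]3[C@H]42 | intermediate
34 | saturated cis-fused γ-lactone on ring A | O=C1OC[C@@H]2[C@H]1C[C@H]4C[C@@H]3[C@H](CO[Si](C(C)C)(C(C)C)C(C)C)[C@H](C=C)C[C@@H]3[C@H]42 | intermediate
35 | lactone alcohol (ring C CH2OH) | O=C1OC[C@@H]2[C@H]1C[C@H]4C[C@@H]3[C@H](CO)[C@H](C=C)C[C@@H]3[C@H]42 | intermediate
36 | lactone iodide (ring C CH2I) | O=C1OC[C@@H]2[C@H]1C[C@H]4C[C@@H]3[C@H](CI)[C@H](C=C)C[C@@H]3[C@H]42 | intermediate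
37 | lactone triphenylphosphonium iodide | O=C1OC[C@@H]2[C@H]1C[C@H]4C[C@@H]3[C@H](C[P+](c5ccccc5)(c5ccccc5)c5ccccc5)[C@H](C=C)C[C@@H]3[C@H]42.[I-] | intermediate
38 | phosphorus ylide from 37 | O=C1OC[C@@H]2[C@H]1C[C@H]4C[C@@H]3[C@H](C=P(c5ccccc5)(c5ccccc5)c5ccccc5)[C@H](C=C)C[C@@H]3[C@H]42 | intermediate
39 | Z-configured Wittig triene | O=C1OC[C@@H]2[C@H]1C[C@H]4C[C@@H]3[C@H](/C=C\[C@H](CO[Si](c5ccccc5)(c5ccccc5)C(C)(C)C)[C@@H](C5OCCO5)C=C)[C@H](C=C)C[C@@H]3[C@H]42 | intermediate
40 | pentacyclic lactone with ring D (cis,cis-cycloocta-1,5-diene; trans CH2OSi and dioxolanyl groups) | O=C1OC[C@@H]2[C@H]1C[C@H]4C[C@@H]3[C@@H]5/C=C\[C@H](CO[Si](c6ccccc6)(c6ccccc6)C(C)(C)C)[C@@H](C6OCCO6)/C=C\[C@@H]5C[C@@H]3[C@H]42 | intermediate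
41 | ring A carboxylic acid with cis CH2SePh | OC(=O)[C@@H]1C[C@H]2C[C@@H]3[C@@H]4/C=C\[C@H](CO[Si](c5ccccc5)(c5ccccc5)C(C)(C)C)[C@@H](C5OCCO5)/C=C\[C@@H]4C[C@@H]3[C@H]2[C@@H]1C[Se]c6ccccc6 | intermediate
42 | ring A carboxylic acid with cis methyl | OC(=O)[C@@H]1C[C@H]2C[C@@H]3[C@@H]4/C=C\[C@H](CO[Si](c5ccccc5)(c5ccccc5)C(C)(C)C)[C@@H](C5OCCO5)/C=C\[C@@H]4C[C@@H]3[C@H]2[C@@H]1C | intermediate
43 | ring A methyl ketone (acetyl cis to methyl) | CC(=O)[C@@H]1C[C@H]2C[C@@H]3[C@@H]4/C=C\[C@H](CO[Si](c5ccccc5)(c5ccccc5)C(C)(C)C)[C@@H](C5OCCO5)/C=C\[C@@H]4C[C@@H]3[C@H]2[C@@H]1C | intermediate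
44 | ring D primary alcohol | CC(=O)[C@@H]1C[C@H]2C[C@@H]3[C@@H]4/C=C\[C@H](CO)[C@@H](C5OCCO5)/C=C\[C@@H]4C[C@@H]3[C@H]2[C@@H]1C | intermediate
45 | ring D carboxylic acid | CC(=O)[C@@H]1C[C@H]2C[C@@H]3[C@@H]4/C=C\[C@H](C(O)=O)[C@@H](C5OCCO5)/C=C\[C@@H]4C[C@@H]3[C@H]2[C@@H]1C | intermediate
46 | N-succinimidyl ester of 45 | CC(=O)[C@@H]1C[C@H]2C[C@@H]3[C@@H]4/C=C\[C@H](C(=O)ON5C(=O)CCC5=O)[C@@H](C5OCCO5)/C=C\[C@@H]4C[C@@H]3[C@H]2[C@@H]1C | intermediate
47 | ornithine amide acid (N5-acyl-N2-Boc-L-ornithine) | CC(=O)[C@@H]1C[C@H]2C[C@@H]3[C@@H]4/C=C\[C@H](C(=O)NCCC[C@H](NC(=O)OC(C)(C)C)C(O)=O)[C@@H](C5OCCO5)/C=C\[C@@H]4C[C@@H]3[C@H]2[C@@H]1C | intermediate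
48 | acyl Meldrum's acid derived from 47 | CC(=O)[C@@H]1C[C@H]2C[C@@H]3[C@@H]4/C=C\[C@H](C(=O)NCCC[C@H](NC(=O)OC(C)(C)C)C(=O)C5C(=O)OC(C)(C)OC5=O)[C@@H](C5OCCO5)/C=C\[C@@H]4C[C@@H]3[C@H]2[C@@H]1C | intermediate
49 | N-Boc tetramic acid ((S)-5-substituted 1-Boc-pyrrolidine-2,4-dione) | CC(=O)[C@@H]1C[C@H]2C[C@@H]3[C@@H]4/C=C\[C@H](C(=O)NCCC[C@@H]5N(C(=O)OC(C)(C)C)C(=O)CC5=O)[C@@H](C5OCCO5)/C=C\[C@@H]4C[C@@H]3[C@H]2[C@@H]1C | intermediate
50 | seco aldehyde (free tetramic acid and ring D aldehyde) | CC(=O)[C@@H]1C[C@H]2C[C@@H]3[C@@H]4/C=C\[C@H](C(=O)NCCC[C@@H]5NC(=O)CC5=O)[C@@H](C=O)/C=C\[C@@H]4C[C@@H]3[C@H]2[C@@H]1C | intermediate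
51 | Combamide C | CC(=O)[C@@H]1C[C@H]2C[C@@H]3[C@@H]4/C=C\[C@@H]5C(=O)NCCC[C@@H]6NC(=O)/C(=C/[C@H]5/C=C\[C@@H]4C[C@@H]3[C@H]2[C@@H]1C)C6=O | target

**Totals**
Total step count: 33 (ornithine unit steps 1–3, fragment 2 steps 4–9, main line steps 10–33).
Longest linear sequence: 24 steps (19 → 51, steps 10–33).

**Three steps most likely to fail**

Step 33 (deprotection and macrocyclising Knoevenagel condensation). The free α-vinyl aldehyde can epimerise or oligomerise before the strained 11-membered ring closes. The fallback sets out from 49 and comes back at 51. The tetramic acid enol of 49 is silylated (t-BuMe2SiCl, imidazole, DMF) to the O-silyl tetramate F1. Under high dilution Me3SiOTf or BF3·OEt2 (CH2Cl2, −78 °C) opens the dioxolane to an oxocarbenium ion, which the silyl enol ether captures (intramolecular Mukaiyama-type acetal aldol), so the aldehyde is never set free; this gives the macrocyclic 2-hydroxyethyl ether F2. TFA then removes the Boc group, and the β-alkoxy group is eliminated from the 1,3-dicarbonyl unit (a trace of DBU if needed) to give 51.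

Step 24 (Wittig union). The phosphonium centre sits on the crowded all-cis face of ring C, so salt formation (step 23), ylide generation and the addition may all be slow, and the aldehyde 18 is epimerisable. The fallback exchanges the roles of the partners; it sets out from 35 and 18 and comes back at 39. Alcohol 35 is oxidised (Dess–Martin periodinane, NaHCO3, 0 °C) to the ring C aldehyde F3, which is used at once. Aldehyde 18 is reduced (NaBH4, MeOH) to the alcohol F4, converted (I2, PPh3, imidazole) into the iodide F5 and (PPh3, MeCN, 80 °C) into the unhindered phosphonium iodide F6. NaN(SiMe3)2 (THF, −78 °C) gives the ylide F7, which adds to F3 at −78 °C to give 39.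

Step 9 (Nef reaction). The buffered TiCl3 hydrolysis may be low-yielding next to the acid-sensitive dioxolane and gives an epimerisable aldehyde. The fallback sets out from 17 and comes back at 18. The nitro group is reduced to the oxime F8 with SnCl2, PhSH and Et3N (MeCN, rt). The oxime is then exchanged onto glyoxylic acid (aq. glyoxylic acid, NaOAc, THF, rt), which releases 18 under nearly neutral conditions.

**Further compounds**
F1 | step 33 | O-silyl tetramate (4-tert-butyldimethylsilyloxy-3-pyrrolin-2-one form of 49) | CC(=O)[C@@H]1C[C@H]2C[C@@H]3[C@@H]4/C=C\[C@H](C(=O)NCCC[C@@H]5N(C(=O)OC(C)(C)C)C(=O)C=C5O[Si](C)(C)C(C)(C)C)[C@@H](C5OCCO5)/C=C\[C@@H]4C[C@@H]3[C@H]2[C@@H]1C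
F2 | step 33 | macrocyclic 2-hydroxyethyl ether (N-Boc; mixture at the two transient centres) | CC(=O)[C@@H]1C[C@H]2C[C@@H]3[C@@H]4/C=C\[C@@H]5C(=O)NCCC[C@@H]6N(C(=O)OC(C)(C)C)C(=O)C(C(OCCO)[C@H]5/C=C\[C@@H]4C[C@@H]3[C@H]2[C@@H]1C)C6=O
F3 | step 24 | ring C aldehyde (lactone 35 with CHO in place of CH2OH) | O=C1OC[C@@H]2[C@H]1C[C@H]4C[C@@H]3[C@H](C=O)[C@H](C=C)C[C@@H]3[C@H]42
F4 | step 24 | (2R,3S)-2-{[(tert-butyldiphenylsilyl)oxy]methyl}-3-(1,3-dioxolan-2-yl)pent-4-en-1-ol | C=C[C@H](C1OCCO1)[C@@H](CO[Si](c2ccccc2)(c2ccccc2)C(C)(C)C)CO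
F5 | step 24 | iodide of F4 | C=C[C@H](C1OCCO1)[C@@H](CO[Si](c2ccccc2)(c2ccccc2)C(C)(C)C)CI
F6 | step 24 | triphenylphosphonium iodide from F5 | C=C[C@H](C1OCCO1)[C@@H](CO[Si](c2ccccc2)(c2ccccc2)C(C)(C)C)C[P+](c2ccccc2)(c2ccccc2)c2ccccc2.[I-]
F7 | step 24 | ylide from F6 | C=C[C@H](C1OCCO1)[C@@H](CO[Si](c2ccccc2)(c2ccccc2)C(C)(C)C)C=P(c2ccccc2)(c2ccccc2)c2ccccc2
F8 | step 9 | oxime of 18 (E/Z mixture) | C=C[C@H](C1OCCO1)[C@@H](CO[Si](c2ccccc2)(c2ccccc2)C(C)(C)C)C=NO
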